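Readings and results stem from a simulated flask for an exercise, and the scatter is random.

Hours are the unit here. You charge substrate, coupling partner and free catalyst. The catalyst passes through catalyst intermediates A and B, and each pass releases product.

| setting | amber | teal | ochre | flask |
|---|---|---|---|---|
| substrate | 0.046 M | 0.046 M | 0.092 M | 0.046 M |
| coupling partner | 0.028 M | 0.041 M | 0.0552 M | 0.0552 M |
| free catalyst | 1.1 mM | 1.1 mM | 1.1 mM | 1.1 mM |
| remark | run made earlier | run made earlier | run made earlier |  |

| run | time / h | product / % |
|---|---|---|
| amber | 2.50 | 5.8 |
| amber | 6.00 | 12.6 |
| amber | 12.0 | 22.4 |
| amber | 30.0 | 39.9 |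
| teal | 2.50 | 5.9 |
| teal | 6.00 | 16.3 |
| teal | 12.0 | 29.6 |
| teal | 30.0 | 54.8 |
| ochre | 2.50 | 3.6 |
| ochre | 6.00 | 9.9 |
| ochre | 12.0 | 18.9 |
| ochre | 30.0 | 36.6 |

(standard deviation of a reading: 0.5 percentage points)

- apparent order in free catalyst when 50% of the substrate are converted (percent change of the rate of making product for one percent more free catalyst charged)

- the earlier runs were read with a standard deviation of 0.5 percentage points
- reactions considered so far: substrate + free catalyst -> catalyst intermediate A; coupling partner + catalyst intermediate A -> catalyst intermediate B; catalyst intermediate B <-> free catalyst + product; coupling partner -> decomposed reagent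
- no earlier run changes the charge of free catalyst; that part of a forecast is a guess

Read the runs as a ladder of times, and count what is left, not what is made.

The first rung is one catalyst turn. Between 2.50 h and 6.00 h, the teal run makes 4.78 mM of product on 1.1 mM of catalyst, so one turn takes about 0.805 h.

The second rung is the coupling partner. At 30.0 h, ochre has made 1.34 times teal's product. Its partner charge is 1.35 times teal's, while its substrate charge is twice teal's. So I treat the partner as decaying pseudo-first-order. Let f be the fraction of partner left, counting only what product has used, and P the product made. The partner half-life t_B is the time in which f halves at a fixed catalyst charge. I read it from the teal run at time t = 30.0 h: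

f = 1 − P/[partner charge] = 38.5%

t_B = t × ln 2 / (−ln f) = 21.8 h

One catalyst turn is far shorter than t_B, so I let the catalyst forms follow the partner.

The next rung is the partner's decomposition, which I do not separate here.

For the flask, half conversion uses about 23.0 mM of 0.0552 M partner:

f = 58.3%, so t = 16.9 h

My guess is that t_B scales inversely with the catalyst charge. That gives order one, plus an excess I cannot size. The forecast says 1.12: “so less partner has decomposed and the rate at that conversion is somewhat higher”.

    substrate + free catalyst → catalyst intermediate A (k = 6.90 /M/min)
    coupling partner + catalyst intermediate A → catalyst intermediate B (k = 0.860 /M/min)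
    catalyst intermediate B ⇌ free catalyst + product (K = 0.0160 M, k = 0.0640 /min)
    coupling partner → decomposed reagent (k = 1.50 × 10⁻⁴ /min)

The flask gives 1.2, so the forecast held. The flask reaches half conversion at 17.9 h, later than the 16.9 h reckoned from t_B. Now put t_B on the amber run. With t_B, f in the amber run after 30.0 h is reckoned at 38.5% again, which gives 37.4% of the substrate as product; the reading is 39.9%.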